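## Structural features

The target is a germacrane-type sesquiterpene lactone. The locants used throughout are C1 (ring ketone), C2, C3, C4 (methylated oxirane carbon), C5 (oxirane CH), C6 (lactone O–CH), C7, C8 (acyloxy CH), C9, C10 (CH–CH3), C11 (lactone α-carbon), C12 (lactone C=O) and C13 (CH2OAc). A ten-membered carbocycle C1–C10 is fused across C6–C7 to a five-membered α,β-unsaturated γ-lactone (C7=C11). It also carries a cis-4,5-epoxide and, at C8, an ester of 2-(hydroxymethyl)acrylic acid. C4, C5 and C6 are contiguous stereocentres (4R,5S,6S). C8 (S) is separated from C6 only by the sp2 carbon C7, and C10 (R) stands 1,3 to C8 and α to the C1 ketone. The fragile groups are the epoxide that faces the C1 carbonyl across the ring (acid-triggered transannular opening), the γ-acidic C6–H of the butenolide, the primary allylic acetate at C13 (SN2′ displacement, acyl transfer), the Michael-accepting hydroxymethylacrylate and the epimerisable C10. The real difficulty is to close the medium ring with a cis C4–C5 unit and to pass the configuration of one secure centre (C8) on to C4, C5, C6 and C10 in a flexible ring. The key step exploits two facts. C1 (as its enol C1=C10) and C4=C5 (the alkene behind the epoxide) are the ends of the 1,5-diene C10=C1–C2–C3–C4=C5, the retron of a bicyclo[2.2.0]hexane cycloreversion. The carbons C5–C10, with the C6 carbonyl and the C8 oxygen, map onto a 5-oxygenated 3-methylcyclohexenone.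

## Logic of the disconnections

35 ⇒ 34 ⇒ 31 + 33. The acyl C–O bond at C8 and the O–Si bond of the side chain are cut. The acrylate is a Michael acceptor that would not survive enolate, peroxide or hydride chemistry, so it is attached last. Five carbons and the most reactive alkene leave the problem. The forward step must acylate a hindered secondary allylic alcohol under near-neutral conditions, and the final desilylation must spare the epoxide that faces the C1 ketone.

31 ⇒ 29 (through 30). The C8 O–H goes back to O–Si, and the C1 carbonyl with its C10–H goes back to the silyl enol ether C1=C10. Keeping C1 masked through all enolate chemistry leaves C6 as the only ketone, and the C10 centre is removed from the problem until the end. The forward step must protonate C10 to the 10R epimer (or let it equilibrate) without opening the epoxide.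

29 ⇒ 27 (through 28) ⇒ 25 ⇒ 20 + 23. The lactone O–C12 bond and the C6–H bond are cut, then C7=C11 is taken back to an aldol C7–C11 bond. The C6 ketone left by the ring expansion has C7 as its only enolisable α-carbon. The keto ester 23 brings C11, C12 and the oxygenated C13 in one piece; a plain pyruvate would leave C13 as a methyl group. The lactone and three carbons disappear, and C6 becomes the product of a hydride addition steered by the neighbouring epoxide. The forward sequence demands dehydration toward C7 (secured by eliminating while C6 is still a ketone), an alkene geometry with the ester syn to C6, and a 1,2-reduction anti to the epoxide.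

23 ⇒ 22 ⇒ 21 and 33 ⇒ 32 ⇒ 21. Both three-carbon reagents come from one acrylate, by cleavage of its C=C bond or hydrolysis of its ester. The forward steps need only an ozonolysis that tolerates the acetate and a saponification that tolerates the silyl ether.

20 ⇒ 19. Both oxirane C–O bonds are cut. While C6 is a ketone the alkene is an enone, so a nucleophilic oxidant reaches it and leaves the electron-rich enol ether alone, and the epoxide can then control C6. The forward step must keep the cis geometry and choose the face through the ring conformation set by C8.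

19 ⇒ 17 (through 18). The C1–C4 and C5–C10 bonds are re-formed, turning the ten-membered diene into a tricycle with two fused four-membered rings. The medium ring is replaced by small rings that are easy to make. The forward thermolysis must cleave these two bonds and not the two made by light, must leave or allow equilibration to cis C4=C5, and must stop before a Cope rearrangement.

17 ⇒ 10 + 16. The C1–C10 and C4–C5 bonds are cut ([2+2]). Two monofunctional rings result. The forward step must be head-to-tail. 16 is given a tert-butyldimethylsilyl rather than a trimethylsilyl enol ether so that the masked C1 ketone lasts to the end.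

10 ⇒ 9 ⇒ 8 ⇒ 7 ⇒ 6 ⇒ 5 ⇒ 4 ⇒ 3 ⇒ 2 ⇒ 1. The C10–CH3 bond is cut (conjugate addition, then dehydrogenation), which keeps the carbonyl where it is. A 1,2-addition followed by oxidative 1,3-transposition would move the carbonyl to the other side of the stereocentre and give the mirror-image enone. Further back stand a β-elimination, cleavage of the exocyclic C–C bond at the quaternary carbinol, deoxygenation at the central carbinol and protection. The chiral pool supplies C8; the forward steps must not eliminate the second silyloxy group.

16 ⇒ 15 ⇒ 12 ⇒ 11. The O–Si bond and the ring C–CH3 bond are cut. The forward steps need monomethylation of a four-membered ketone (through its imine) and enol silylation on the substituted side.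

## Other disconnections considered

Alternative 1: The cut is C8–C9, made while the C1–C6 bond of a six-membered ring breaks. In the forward sense the potassium alkoxide of the dialkenylcyclohexenol A1 (KH, 18-crown-6) would undergo an anionic oxy-Cope shift, and C-protonation of the dienolate would give the ten-membered dienone A2.
- In its favour: the cis C4=C5 bond is inherited from the six-membered ring, so no geometric equilibration is needed; on this point it is better than the chosen plan. The reaction runs at or below room temperature instead of 200 °C, which is also better. A2 has the same functional pattern as 19, so the endgame would be equal.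
- Against it here: C8 is created in the key step from the enol ether geometry and a chair transition state instead of being taken from the chiral pool. A1 needs two adjacent fully substituted carbons of defined relative and absolute configuration, and the dienolate of a β-alkoxy ketone can lose the C8 alkoxide under the strongly basic conditions.
- Comparison: on structure the two plans converge on the same ring. On mechanism the sigmatropic shift is more predictable in geometry but less secure in absolute configuration. On step economy the enantioselective construction of A1 is expected to cost about as many steps as 1 to 17.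

Alternative 2: The cuts are C2–C3, C6–C7 and C8–C9. In the forward sense zerovalent nickel (Ni(cod)2, PPh3) would link two molecules of isoprene A3 into a bis-allyl chain and insert the alkyne of enyne A4, closing the triene A5 on reductive elimination.
- In its favour: the whole carbocycle comes in one catalytic step from three C5 units, which is better than the chosen plan in step economy for the skeleton. The diene C13=C11–C7=C8 of A5 could take up oxygen at C8 and C13 with the double bond moving to C7=C11, which would avoid the alkene-geometry question of step 19; on that point it is also better.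
- Against it here: the two isoprene units can couple in four orientations and the terminal alkyne can oligomerise on nickel. A5 is achiral and has no oxygen at C1, C6 or C8. Three trisubstituted alkenes would have to be told apart, and every stereocentre would need a later catalyst-controlled step.
- Comparison: the skeleton is built faster, but the functionalisation is longer and less controlled. The chosen plan brings C8 as a fixed centre and the C1 and C6 oxygens already in place.

Alternative 3: The cut is C1–C2, with C1 migrating away from C6. In the forward sense Bu3SnH with AIBN would convert iodide A6 into the C2 radical, which adds to the C1 carbonyl; the alkoxy radical would then cleave C1–C6 and the stabilised C6 radical would take up hydrogen to give A7.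
- In its favour: the butenolide with its C13 acetate and the C8 and C10 centres are in place before the ring expansion, and the conditions are neutral. Only epoxidation, deprotection and acylation remain, so the sequence after the key step is shorter; on this point it is better than the chosen plan.
- Against it here: A6 needs a fully substituted C6 bearing the lactone oxygen, the fused butenolide and a cis iodoalkenyl chain, a long synthesis in its own right. The six-membered closure onto a carbonyl competes with direct reduction of the primary radical. The C6 radical is delocalised toward C4 and C11, so hydrogen transfer can give positional isomers and can scramble the C4=C5 geometry, and the C6 configuration is set without an obvious control element.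
- Comparison: on structure it is the most convergent late intermediate. On mechanism the chosen plan relies on strain release in a closed-shell thermolysis, not on a radical chain with several exits. On overall step economy the effort is moved into the preparation of A6.

Key step: step 13

Remark: the medium-ring compounds are described with the target locants C1–C13 defined above.
Remark (correction): methyl addition to the carbonyl of 8 followed by oxidative 1,3-transposition would place the new carbonyl on the other side of the silyloxy carbon and give the (R)-enantiomer of 10; steps 8 and 9 keep the carbonyl in place.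
Remark (precursor design): a free C1 ketone would compete with C6 in the enolisation of step 18, so 16 carries a tert-butyldimethylsilyl enol ether and C1 stays masked until step 21.
Remark: the keto ester 23 carries the C13 oxygen, which a simple pyruvate would not provide.
Assumption: the C1=C10 enol ether in 18, 19, 20 and 24–29 is drawn with C2 and C9 cis; its geometry is erased in step 21.

## Route

Step 1
Reactants: 1 (−)-quinic acid
Product: 2 methyl quinate, methyl (1S,3R,4S,5R)-1,3,4,5-tetrahydroxycyclohexane-1-carboxylate
Conditions: MeOH, Amberlyst 15 (H+ form), reflux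
Reagents that add atoms: methanol, CO
Why: Fischer esterification on an acidic resin; no stereocentre is involved.

Step 2
Reactants: 2 methyl quinate
Product: 3 methyl 3,5-bis-O-(tert-butyldimethylsilyl)quinate (C1 and C4 hydroxyls free)
Conditions: TBSCl (2.2 equiv), Et3N, DMAP (cat.), DMF, 0 °C to rt
Reagents that add atoms: tert-butyldimethylsilyl chloride, CC(C)(C)[Si](C)(C)Cl
Why: Selective silylation; the tertiary C1 hydroxyl and the C4 hydroxyl, which is flanked on both sides once its neighbours are silylated, should react slowest.

Step 3
Reactants: 3 methyl 3,5-bis-O-TBS-quinate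
Product: 4 methyl 3,5-bis-O-TBS-4-O-(imidazol-1-ylthiocarbonyl)quinate
Conditions: 1,1′-thiocarbonyldiimidazole, DMAP (cat.), CH2Cl2, reflux
Reagents that add atoms: 1,1′-thiocarbonyldiimidazole, S=C(n1ccnc1)n1ccnc1
Why: Thioacylation of the only free secondary hydroxyl; the tertiary hydroxyl is too hindered to react.

Step 4
Reactants: 4 thiocarbonylimidazolide
Product: 5 methyl (3S,5S)-3,5-bis(tert-butyldimethylsilyloxy)-1-hydroxycyclohexane-1-carboxylate
Conditions: n-Bu3SnH, AIBN (cat.), PhMe, 100 °C
Reagents that add atoms: none
Why: Barton–McCombie deoxygenation of the secondary thiocarbonyl derivative; the two silyloxy centres are untouched and only change descriptor because the substituent ranking changes.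

Step 5
Reactants: 5 hydroxy ester
Product: 6 (3S,5S)-3,5-bis(tert-butyldimethylsilyloxy)-1-(hydroxymethyl)cyclohexan-1-ol
Conditions: NaBH4, EtOH, 0 °C to rt
Reagents that add atoms: none
Why: α-Hydroxy esters are activated enough for borohydride reduction to the 1,2-diol.

Step 6
Reactants: 6 diol
Product: 7 (3S,5S)-3,5-bis(tert-butyldimethylsilyloxy)cyclohexan-1-one
Conditions: NaIO4, MeOH–H2O, 0 °C
Reagents that add atoms: none
Why: Periodate glycol cleavage; the tertiary carbinol becomes the ketone of a C2-symmetric trans-disilyloxy ketone.

Step 7
Reactants: 7 bis(silyloxy) ketone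
Product: 8 (S)-5-(tert-butyldimethylsilyloxy)cyclohex-2-en-1-one
Conditions: DBU (1.1 equiv), CH2Cl2, 0 °C
Reagents that add atoms: none
Why: E1cB β-elimination of one silyloxy group; the C2 symmetry of 7 makes both eliminations give the same enantiomer, and low temperature avoids the second elimination to a phenol.

Step 8
Reactants: 8 enone
Product: 9 (3S,5S)-5-(tert-butyldimethylsilyloxy)-3-methyl-1-(trimethylsilyloxy)cyclohex-1-ene (3,5-trans)
Conditions: Me2CuLi (from MeLi and CuI), TMSCl, THF, −78 °C
Reagents that add atoms: lithium dimethylcuprate Me2CuLi, [Li+].C[Cu-]C; chlorotrimethylsilane, C[Si](C)(C)Cl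
Why: Cuprate conjugate addition with in situ enolate silylation; methyl should add anti to the C5 silyloxy group, and this transient centre is removed in step 9.

Step 9
Reactants: 9 trimethylsilyl enol ether
Product: 10 (S)-5-(tert-butyldimethylsilyloxy)-3-methylcyclohex-2-en-1-one
Conditions: Pd(OAc)2 (1.05 equiv), MeCN, rt
Reagents that add atoms: none
Why: Saegusa–Ito oxidation; the palladium enolate can only eliminate hydride from the methyl-bearing carbon, so the enone returns with the carbonyl in its original position and the silyloxy centre unchanged.

Step 10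
Reactants: 11 cyclobutanone
Product: 12 N-cyclobutylidenepropan-2-amine
Conditions: i-PrNH2, TiCl4, Et2O, 0 °C to rt
Reagents that add atoms: isopropylamine, CC(C)N
Why: Imine formation with TiCl4 as water scavenger; the imine allows clean monoalkylation, which the self-condensing ketone enolate does not.

Step 11
Reactants: 12 N-cyclobutylidenepropan-2-amine
Product: 15 2-methylcyclobutanone (racemic), via lithiated imine 13 (not isolated), via methylated imine 14 (not isolated)
Conditions: LiN(i-Pr)2 (LDA), THF, 0 °C; MeI, −78 °C to rt; aq. oxalic acid, Et2O, rt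
Reagents that add atoms: iodomethane, CI; water, O
Why: Aza-enolate alkylation followed by two-phase imine hydrolysis; the new centre is racemic and becomes sp2 in step 12.

Step 12
Reactants: 15 2-methylcyclobutanone
Product: 16 1-(tert-butyldimethylsilyloxy)-2-methylcyclobut-1-ene
Conditions: TBSOTf, Et3N, CH2Cl2, 0 °C to rt
Reagents that add atoms: tert-butyldimethylsilyl triflate, CC(C)(C)[Si](C)(C)OS(=O)(=O)C(F)(F)F
Why: Enol silylation under equilibrating conditions should favour the more substituted enol ether; ring strain is the same for both regioisomers.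

Step 13
Reactants: 10 (S)-5-(tert-butyldimethylsilyloxy)-3-methylcyclohex-2-en-1-one; 16 1-(tert-butyldimethylsilyloxy)-2-methylcyclobut-1-ene
Product: 17 cis-anti-cis photoadduct, (1S,2R,5S,6S,9S)-2,9-bis(tert-butyldimethylsilyloxy)-1,5-dimethyltricyclo[4.4.0.0(2,5)]decan-7-one (target locants: new bonds C1–C10 and C4–C5; 1R,4S,5S,8S,10S)
Conditions: hν (medium-pressure Hg lamp, uranium-glass filter, λ > 330 nm), 16 (5 equiv), CH2Cl2, −40 °C; then basic Al2O3
Reagents that add atoms: none
Why: Excitation of 10 and intersystem crossing give the enone triplet, which adds stepwise to the electron-rich alkene 16 through a 1,4-biradical; the closest known reaction type is the intermolecular enone–alkene [2+2] photocycloaddition of cyclohexenones with enol ethers and cyclobutenes, whose adducts open on heating to cyclodeca-1,5-dienes. The four-membered ring C1–C10–C5–C4 is closed as an intermolecular two-bond annulation, the second bond by recombination of the 1,4-biradical. The donor oxygen directs the head-to-tail orientation, so the oxygen-bearing C1 bonds to the β-carbon C10 and C4 to the α-carbon C5; this is the selectivity the plan needs, because only it puts the future ketone at C1 and the methyl group at C4. C1 and C4 are cis because they come from the cis double bond of the four-membered ring; C5 and C10 end cis-fused because a trans-fused bicyclo[4.2.0]octanone is strained and any trans adduct is epimerised at the enolisable C5 on basic alumina. The anti arrangement of the outer rings follows from approach of 16 with its CH2–CH2 bridge turned away from the six-membered ring, on the face opposite the C8 silyloxy group. Only C8 survives step 14, so diastereomers at C1, C4, C5 and C10 would converge, whereas a head-to-head adduct would not. Excess 16, low temperature and light above 330 nm suppress enone dimerisation and secondary photolysis of the product ketone.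

Step 14
Reactants: 17 photoadduct
Product: 19 (1(10)E,4Z,8S)-1,8-bis(tert-butyldimethylsilyloxy)-4,10-dimethylcyclodeca-1(10),4-dien-6-one (target locants; cis C4=C5), via 4E dienone 18 (not isolated)
Conditions: PhMe (degassed, base-washed sealed tube), 200 °C; then (PhS)2 (10 mol %), visible light, rt
Reagents that add atoms: none
Why: Homolysis of the shared C1–C4 bond of the bicyclo[2.2.0]hexane gives a cyclohexane-1,4-diyl that fragments the C5–C10 bond (formal retro-[2+2]) and releases the strain of two four-membered rings. A chair diyl with the C10 methyl equatorial predicts the trans C4=C5 isomer 18 first. Reversible thiyl-radical addition then equilibrates it to the cis enone, the less strained geometry in a ten-membered ring. Conjugation of C4=C5 with C6=O disfavours Cope rearrangement, and C8 is untouched.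

Step 15
Reactants: 19 cis dienone
Product: 20 (4R,5R,8S)-1,8-bis(tert-butyldimethylsilyloxy)-4,5-epoxy-4,10-dimethylcyclodec-1(10)-en-6-one (cis-epoxide; target locants)
Conditions: t-BuOOH, benzyltrimethylammonium hydroxide (cat.), THF, 0 °C
Reagents that add atoms: tert-butyl hydroperoxide, CC(C)(C)OO
Why: Weitz–Scheffer nucleophilic epoxidation (conjugate addition of the peroxide anion at C4, then closure of the enolate on oxygen); the electron-rich enol ether is inert to this oxidant, the ring holds C3 and C6 cis, and attack on the outer face of the conformer with the C8 silyloxy group pseudo-equatorial is expected to give the epoxide configuration of the target.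

Step 16
Reactants: 21 ethyl 2-(hydroxymethyl)acrylate
Product: 22 ethyl 2-(acetoxymethyl)acrylate
Conditions: Ac2O, pyridine, DMAP (cat.), CH2Cl2, 0 °C
Reagents that add atoms: acetic anhydride, CC(=O)OC(C)=O
Why: Standard acetylation of a primary allylic alcohol.

Step 17
Reactants: 22 ethyl 2-(acetoxymethyl)acrylate
Product: 23 ethyl 3-acetoxy-2-oxopropanoate
Conditions: O3, CH2Cl2, −78 °C; Me2S
Reagents that add atoms: ozone, [O-][O+]=O
Why: Ozonolysis of a 1,1-disubstituted acrylate with reductive work-up gives the α-keto ester and formaldehyde.

Step 18
Reactants: 20 epoxy ketone; 23 ethyl 3-acetoxy-2-oxopropanoate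
Product: 25 aldol adduct, 20 carrying at C7 the group C(OH)(CH2OAc)CO2Et (mixture at C7 and C11), via lithium enolate 24 (not isolated)
Conditions: LiN(i-Pr)2 (LDA), THF, −78 °C; 23, −78 °C; AcOH quench at −78 °C
Reagents that add atoms: none
Why: Kinetic deprotonation can only occur at C7 (C5 is an oxirane carbon and C1 is masked), and the lithium enolate adds to the highly electrophilic keto group of 23 (aldol addition to an α-keto ester); both new centres are removed in step 19, and the low temperature and acidic quench limit retro-aldol, acetyl migration and loss of the C8 silyloxy group.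

Step 19
Reactants: 25 aldol adduct
Product: 27 (7(11)Z)-alkylidene keto ester, C7=C11(CO2Et)CH2OAc with the ester syn to C6 (4R,5R,8S), via tertiary mesylate 26 (not isolated)
Conditions: MsCl, Et3N, CH2Cl2, −20 °C to rt
Reagents that add atoms: none
Why: Mesylation of the tertiary alcohol and E1cB elimination through the C6 enolate; only C7–H is acidic, so the alkene is placed at C7=C11 and not toward C13, while the geometry with the ester syn to C6 is needed for step 20 and is not assured (see the risks).

Step 20
Reactants: 27 alkylidene keto ester
Product: 29 (4R,5S,6S,8S)-13-acetoxy-1,8-bis(tert-butyldimethylsilyloxy)-4,5-epoxygermacra-1(10),7(11)-dien-12,6-olide, via hydroxy ester 28 (not isolated)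
Conditions: NaBH4, CeCl3·7H2O, MeOH–THF, −78 °C to 0 °C
Reagents that add atoms: none
Why: Luche 1,2-reduction; cerium chelated between the C6 carbonyl and the oxirane oxygen exposes the face anti to C4, which should give the anti (erythro) epoxy alcohol, that is 6S, and the cis γ-hydroxy ester closes to the butenolide with loss of ethanol.

Step 21
Reactants: 29 bis-silyl butenolide
Product: 31 (4R,5S,6S,8S,10R)-13-acetoxy-4,5-epoxy-8-hydroxy-1-oxogermacr-7(11)-en-12,6-olide, via 8-silyloxy ketone 30 (not isolated)
Conditions: HF·pyridine, pyridine, THF, 0 °C to rt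
Reagents that add atoms: none
Why: Fluoride-assisted Si–O cleavage; the enol ether goes first and the enol ketonises with protonation at C10, which stays epimerisable next to C1=O and is expected to settle as the 10R epimer, and the pyridine buffer should spare epoxide, acetate and lactone.

Step 22
Reactants: 21 ethyl 2-(hydroxymethyl)acrylate
Product: 32 ethyl 2-[(tert-butyldimethylsilyloxy)methyl]acrylate
Conditions: TBSCl, imidazole, CH2Cl2, rt
Reagents that add atoms: tert-butyldimethylsilyl chloride, CC(C)(C)[Si](C)(C)Cl
Why: Standard silylation of a primary alcohol.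

Step 23
Reactants: 32 silyl ether ester
Product: 33 2-[(tert-butyldimethylsilyloxy)methyl]acrylic acid
Conditions: LiOH, THF–H2O, 0 °C; then 1 M HCl to pH 4
Reagents that add atoms: lithium hydroxide LiOH, [Li+].[OH-]
Why: Saponification of the ethyl ester; the primary silyl ether tolerates cold aqueous hydroxide and brief mild acidification.

Step 24
Reactants: 31 hydroxy ketone; 33 silyl-protected acid
Product: 34 8-O-{2-[(tert-butyldimethylsilyloxy)methyl]acryloyl} derivative of 31
Conditions: EDC·HCl, DMAP (0.2 equiv), CH2Cl2, 0 °C to rt
Reagents that add atoms: none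
Why: Steglich esterification of the secondary allylic hydroxyl with retention at C8; low temperature and substoichiometric DMAP limit translactonisation toward O8 and conjugate addition to the acrylate.

Step 25
Reactants: 34 silyl-protected ester
Product: 35 target, (4R,5S,6S,8S,10R)-13-acetoxy-4,5-epoxy-8-[2-(hydroxymethyl)acryloyloxy]-1-oxogermacr-7(11)-en-12,6-olide
Conditions: HF·pyridine, pyridine, THF, 0 °C
Reagents that add atoms: none
Why: Buffered fluoride removes the primary silyl ether under near-neutral conditions, which avoids acid-triggered transannular attack of the C1 carbonyl on the epoxide.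

## Compound list

1 | (−)-quinic acid | C1[C@H]([C@H]([C@@H](C[C@@]1(C(=O)O)O)O)O)O | starting material
2 | methyl quinate | C1[C@H]([C@H]([C@@H](C[C@@]1(C(=O)OC)O)O)O)O | intermediate
3 | methyl 3,5-bis-O-(tert-butyldimethylsilyl)quinate | C1[C@H]([C@H]([C@@H](C[C@@]1(C(=O)OC)O)O[Si](C)(C)C(C)(C)C)O)O[Si](C)(C)C(C)(C)C | intermediate
4 | methyl 3,5-bis-O-TBS-4-O-(imidazol-1-ylthiocarbonyl)quinate | C1[C@H]([C@H]([C@@H](C[C@@]1(C(=O)OC)O)O[Si](C)(C)C(C)(C)C)OC(=S)n1ccnc1)O[Si](C)(C)C(C)(C)C | intermediate
5 | methyl (3S,5S)-3,5-bis(tert-butyldimethylsilyloxy)-1-hydroxycyclohexane-1-carboxylate | C1[C@H](C[C@@H](CC1(C(=O)OC)O)O[Si](C)(C)C(C)(C)C)O[Si](C)(C)C(C)(C)C | intermediate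
6 | (3S,5S)-3,5-bis(tert-butyldimethylsilyloxy)-1-(hydroxymethyl)cyclohexan-1-ol | C1[C@H](C[C@@H](CC1(CO)O)O[Si](C)(C)C(C)(C)C)O[Si](C)(C)C(C)(C)C | intermediate
7 | (3S,5S)-3,5-bis(tert-butyldimethylsilyloxy)cyclohexan-1-one | C1[C@H](C[C@@H](CC1=O)O[Si](C)(C)C(C)(C)C)O[Si](C)(C)C(C)(C)C | intermediate
8 | (S)-5-(tert-butyldimethylsilyloxy)cyclohex-2-en-1-one | O=C1C=CC[C@H](O[Si](C)(C)C(C)(C)C)C1 | intermediate
9 | (3S,5S)-5-(tert-butyldimethylsilyloxy)-3-methyl-1-(trimethylsilyloxy)cyclohex-1-ene | C[Si](C)(C)OC1=C[C@@H](C)C[C@H](O[Si](C)(C)C(C)(C)C)C1 | intermediate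
10 | (S)-5-(tert-butyldimethylsilyloxy)-3-methylcyclohex-2-en-1-one | O=C1C=C(C)C[C@H](O[Si](C)(C)C(C)(C)C)C1 | intermediate
11 | cyclobutanone | O=C1CCC1 | starting material
12 | N-cyclobutylidenepropan-2-amine | CC(C)N=C1CCC1 | intermediate
13 | lithium cyclobut-1-en-1-yl(propan-2-yl)azanide (lithiated imine) | [Li]N(C(C)C)C1=CCC1 | intermediate
14 | N-(2-methylcyclobutylidene)propan-2-amine (racemic) | CC1CCC1=NC(C)C | intermediate
15 | 2-methylcyclobutanone (racemic) | CC1CCC1=O | intermediate
16 | 1-(tert-butyldimethylsilyloxy)-2-methylcyclobut-1-ene | CC1=C(O[Si](C)(C)C(C)(C)C)CC1 | intermediate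
17 | cis-anti-cis photoadduct, (1S,2R,5S,6S,9S)-2,9-bis(tert-butyldimethylsilyloxy)-1,5-dimethyltricyclo[4.4.0.0(2,5)]decan-7-one | O=C1C[C@@H](O[Si](C)(C)C(C)(C)C)C[C@@]2(C)[C@@H]1[C@]3(C)CC[C@@]32O[Si](C)(C)C(C)(C)C | intermediate
18 | (1(10)E,4E,8S)-1,8-bis(tert-butyldimethylsilyloxy)-4,10-dimethylcyclodeca-1(10),4-dien-6-one | O=C1C[C@@H](O[Si](C)(C)C(C)(C)C)C/C(C)=C(O[Si](C)(C)C(C)(C)C)\CC/C(C)=C/1 | intermediate
19 | (1(10)E,4Z,8S)-1,8-bis(tert-butyldimethylsilyloxy)-4,10-dimethylcyclodeca-1(10),4-dien-6-one | O=C1C[C@@H](O[Si](C)(C)C(C)(C)C)C/C(C)=C(O[Si](C)(C)C(C)(C)C)\CC/C(C)=C\1 | intermediate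
20 | (4R,5R,8S)-1,8-bis(tert-butyldimethylsilyloxy)-4,5-epoxy-4,10-dimethylcyclodec-1(10)-en-6-one (cis-epoxide) | CC(C)(C)[Si](C)(C)O[C@H]1C/C(C)=C(O[Si](C)(C)C(C)(C)C)\CC[C@@]2(C)O[C@H]2C(=O)C1 | intermediate
21 | ethyl 2-(hydroxymethyl)acrylate | C=C(CO)C(=O)OCC | starting material
22 | ethyl 2-(acetoxymethyl)acrylate | C=C(COC(C)=O)C(=O)OCC | intermediate
23 | ethyl 3-acetoxy-2-oxopropanoate | CCOC(=O)C(=O)COC(C)=O | intermediate
24 | lithium C6=C7 enolate of 20 | CC(C)(C)[Si](C)(C)O[C@H]1C/C(C)=C(O[Si](C)(C)C(C)(C)C)\CC[C@@]2(C)O[C@H]2C(O[Li])=C1 | intermediate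
25 | aldol adduct, 20 with C(OH)(CH2OAc)CO2Et at C7 (mixture at C7 and C11) | CC(C)(C)[Si](C)(C)O[C@H]1C/C(C)=C(O[Si](C)(C)C(C)(C)C)\CC[C@@]2(C)O[C@H]2C(=O)C1C(O)(COC(C)=O)C(=O)OCC | intermediate
26 | C11 methanesulfonate of 25 | CC(C)(C)[Si](C)(C)O[C@H]1C/C(C)=C(O[Si](C)(C)C(C)(C)C)\CC[C@@]2(C)O[C@H]2C(=O)C1C(OS(C)(=O)=O)(COC(C)=O)C(=O)OCC | intermediate
27 | (7(11)Z)-alkylidene keto ester (4R,5R,8S) | CC(C)(C)[Si](C)(C)O[C@H]1C/C(C)=C(O[Si](C)(C)C(C)(C)C)\CC[C@@]2(C)O[C@H]2C(=O)/C1=C(/COC(C)=O)C(=O)OCC | intermediate
28 | (4R,5S,6S,8S)-6-hydroxy ester from 27 | CC(C)(C)[Si](C)(C)O[C@H]1C/C(C)=C(O[Si](C)(C)C(C)(C)C)\CC[C@@]2(C)O[C@H]2[C@@H](O)/C1=C(/COC(C)=O)C(=O)OCC | intermediate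
29 | (4R,5S,6S,8S)-13-acetoxy-1,8-bis(tert-butyldimethylsilyloxy)-4,5-epoxygermacra-1(10),7(11)-dien-12,6-olide | CC(C)(C)[Si](C)(C)O[C@H]1C/C(C)=C(O[Si](C)(C)C(C)(C)C)\CC[C@@]2(C)O[C@H]2[C@H]2OC(=O)C(COC(C)=O)=C12 | intermediate
30 | (4R,5S,6S,8S,10R)-13-acetoxy-8-(tert-butyldimethylsilyloxy)-4,5-epoxy-1-oxogermacr-7(11)-en-12,6-olide | CC(C)(C)[Si](C)(C)O[C@H]1C[C@@H](C)C(=O)CC[C@@]2(C)O[C@H]2[C@H]2OC(=O)C(COC(C)=O)=C12 | intermediate
31 | (4R,5S,6S,8S,10R)-13-acetoxy-4,5-epoxy-8-hydroxy-1-oxogermacr-7(11)-en-12,6-olide | O[C@H]1C[C@@H](C)C(=O)CC[C@@]2(C)O[C@H]2[C@H]2OC(=O)C(COC(C)=O)=C12 | intermediate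
32 | ethyl 2-[(tert-butyldimethylsilyloxy)methyl]acrylate | C=C(CO[Si](C)(C)C(C)(C)C)C(=O)OCC | intermediate
33 | 2-[(tert-butyldimethylsilyloxy)methyl]acrylic acid | C=C(CO[Si](C)(C)C(C)(C)C)C(=O)O | intermediate
34 | 8-O-{2-[(tert-butyldimethylsilyloxy)methyl]acryloyl} derivative of 31 | C=C(CO[Si](C)(C)C(C)(C)C)C(=O)O[C@H]1C[C@@H](C)C(=O)CC[C@@]2(C)O[C@H]2[C@H]2OC(=O)C(COC(C)=O)=C12 | intermediate
35 | CNP0258719.1 | C=C(CO)C(=O)O[C@H]1C[C@@H](C)C(=O)CC[C@@]2(C)O[C@H]2[C@H]2OC(=O)C(COC(C)=O)=C12 | target

## Step count and least certain steps

Total: 25 steps. Longest linear sequence: 18 steps (steps 1–9, 13–15, 18–21, 24, 25).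

Step 13 (key step). Three contiguous fully substituted carbons (C1, C4, C10) are formed, so slow addition, erosion of the head-to-tail preference and competing enone dimerisation are the likely failures. The fallback sets out from 10 and 15, returns at 19, and makes the cycloaddition intramolecular through a silicon tether between O8 and O1. Aqueous HF in MeCN would free (S)-5-hydroxy-3-methylcyclohex-2-en-1-one F1. Ketone 15 would be converted with i-Pr2SiCl2 and Et3N into its chlorosilyl enol ether and joined to F1 (imidazole) to give the mixed diisopropylsilylene ketal F2. Irradiation would close C1–C10 and C4–C5 inside a seven-membered tether ring, the crossed mode being excluded by strain, to give the tethered tricycle F3 with the four-membered rings syn to O8. HF·pyridine would release the tricyclic diol F4, and TBSOTf with 2,6-lutidine would give the bis-silyl ether F5, which differs from 17 only at the four centres destroyed on heating. The conditions of step 14 would then lead to 19.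

Step 14. Enolisation of the C6 ketone at 200 °C with loss of the C8 silyloxy group, Cope rearrangement of the diene, and incomplete trans-to-cis equilibration are the likely failures. The fallback sets out from 17, returns at 18, and runs the cycloreversion at the carbinol oxidation level, where enolisation is impossible. NaBH4 would give the tricyclic carbinol F6 (either C6 epimer), thermolysis would give the cyclodecadienol F7, and MnO2 would oxidise the allylic alcohol to 18, which is equilibrated to 19 as in step 14.

Step 15. The face of attack depends on a remote centre (C8) through the ring conformation. γ-Deprotonation could also deconjugate the enone, and rotation in the β-peroxy enolate could give the trans epoxide. The fallback sets out from 19, returns at 20, and ties the epoxide face to a carbinol set by reagent control. CBS reduction would give the (6R)-allylic alcohol F8. Hydroxyl-directed epoxidation with VO(acac)2 and t-BuOOH (concerted, so the cis geometry is kept, and syn to the hydroxyl) would give the epoxy alcohol F9. Dess–Martin oxidation would return 20.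

Step 19 (with step 20). Elimination may give the geometry with the ester anti to C6, which cannot lactonise, and base may move the double bond toward C13. The fallback sets out from 20, returns at 29, and closes the lactone before the alkene is made. Aldol addition of the lithium enolate of 20 to ethyl glyoxylate would give the hydroxy ester F10. Zn(BH4)2 reduction and lactonisation would give the α-hydroxy lactone F11. Dess–Martin oxidation would give the α-keto lactone as its enol F12, in which C7=C11 forms inside the ring. Tf2O with pyridine would give the enol triflate F13. Coupling with Bu3SnCH2OH (Pd(PPh3)4, LiCl) would give the C13 alcohol F14, and Ac2O with pyridine would give 29.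

Step 21. Protonation at C10 may be unselective or favour the 10S epimer, and HF may open the epoxide across the ring. The fallback sets out from 29, returns at 30, and replaces substrate control by reagent control. Protonation of the silyl enol ether with phenol, catalysed by a chiral N-triflyl phosphoramide at low temperature, would give 30 with the C8 silyl ether still in place, and buffered HF would then complete step 21. No new compound is made.

## Further compounds

F1 | step 13 | (S)-5-hydroxy-3-methylcyclohex-2-en-1-one | O=C1C=C(C)C[C@H](O)C1
F2 | step 13 | diisopropylsilylene ketal joining O8 of F1 to the enol oxygen of 15 | CC1=C(O[Si](C(C)C)(C(C)C)O[C@H]2CC(C)=CC(=O)C2)CC1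
F3 | step 13 | tethered cis-anti-cis tricycle (four-membered rings syn to O8) | O=C1C[C@@H](O[Si]4(C(C)C)C(C)C)C[C@]2(C)[C@H]1[C@@]3(C)CC[C@]32O4
F4 | step 13 | tricyclic diol from F3 | O=C1C[C@@H](O)C[C@]2(C)[C@H]1[C@@]3(C)CC[C@]32O
F5 | step 13 | bis(tert-butyldimethylsilyl) ether of F4 (diastereomer of 17) | O=C1C[C@@H](O[Si](C)(C)C(C)(C)C)C[C@]2(C)[C@H]1[C@@]3(C)CC[C@]32O[Si](C)(C)C(C)(C)C
F6 | step 14 | C6 carbinol of 17 (either epimer) | OC1C[C@@H](O[Si](C)(C)C(C)(C)C)C[C@@]2(C)[C@@H]1[C@]3(C)CC[C@@]32O[Si](C)(C)C(C)(C)C
F7 | step 14 | C6 carbinol of 18 (either epimer) | OC1C[C@@H](O[Si](C)(C)C(C)(C)C)C/C(C)=C(O[Si](C)(C)C(C)(C)C)\CC/C(C)=C/1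
F8 | step 15 | (6R)-allylic alcohol of 19 | O[C@@H]1C[C@@H](O[Si](C)(C)C(C)(C)C)C/C(C)=C(O[Si](C)(C)C(C)(C)C)\CC/C(C)=C\1
F9 | step 15 | (4R,5S,6R)-epoxy alcohol | CC(C)(C)[Si](C)(C)O[C@H]1C/C(C)=C(O[Si](C)(C)C(C)(C)C)\CC[C@@]2(C)O[C@H]2[C@H](O)C1
F10 | step 19 | glyoxylate aldol adduct of 20 (mixture at C7 and C11) | CC(C)(C)[Si](C)(C)O[C@H]1C/C(C)=C(O[Si](C)(C)C(C)(C)C)\CC[C@@]2(C)O[C@H]2C(=O)C1C(O)C(=O)OCC
F11 | step 19 | 11-hydroxy-12,6-lactone (mixture at C7 and C11) | CC(C)(C)[Si](C)(C)O[C@H]1C/C(C)=C(O[Si](C)(C)C(C)(C)C)\CC[C@@]2(C)O[C@H]2[C@H]2OC(=O)C(O)C12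
F12 | step 19 | 11-hydroxybutenolide (enol of the α-keto lactone) | CC(C)(C)[Si](C)(C)O[C@H]1C/C(C)=C(O[Si](C)(C)C(C)(C)C)\CC[C@@]2(C)O[C@H]2[C@H]2OC(=O)C(O)=C12
F13 | step 19 | C11 enol triflate | CC(C)(C)[Si](C)(C)O[C@H]1C/C(C)=C(O[Si](C)(C)C(C)(C)C)\CC[C@@]2(C)O[C@H]2[C@H]2OC(=O)C(OS(=O)(=O)C(F)(F)F)=C12
F14 | step 19 | 13-hydroxy analogue of 29 | CC(C)(C)[Si](C)(C)O[C@H]1C/C(C)=C(O[Si](C)(C)C(C)(C)C)\CC[C@@]2(C)O[C@H]2[C@H]2OC(=O)C(CO)=C12
F0 | step 21 | none | none
A1 | alternative 1 | (1R,6R)-6-methoxy-1-[(E)-2-(4-methoxybenzyloxy)ethenyl]-3-methyl-6-(prop-1-en-2-yl)cyclohex-2-en-1-ol | O[C@@]1(/C=C/OCc2ccc(OC)cc2)C=C(C)CC[C@@]1(OC)C(C)=C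
A2 | alternative 1 | ten-membered dienone with C8 4-methoxybenzyl ether, C1 methyl enol ether and cis C4=C5 | C1/C(C)=C\C(=O)C[C@@H](OCc2ccc(OC)cc2)C/C(C)=C(OC)/C1
A3 | alternative 2 | isoprene | C=CC(C)=C
A4 | alternative 2 | tert-butyldimethyl[(2-methylidenebut-3-yn-1-yl)oxy]silane | C#CC(=C)CO[Si](C)(C)C(C)(C)C
A5 | alternative 2 | ten-membered triene with trans C1=C10, cis C4=C5, cis C7=C8 and the C11=C13 branch | C=C(CO[Si](C)(C)C(C)(C)C)/C1=C/C/C(C)=C/CC/C(C)=C\C1
A6 | alternative 3 | butenolide-fused cyclohexanone with a (Z)-5-iodo-3-methylpent-2-enyl... chain at C6, (Z)-4-iodo-2-methylbut-1-enyl group as drawn | CC(C)(C)[Si](C)(C)O[C@H]1C[C@@H](C)C(=O)[C@]2(/C=C(C)\CCI)OC(=O)C(COC(C)=O)=C12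
A7 | alternative 3 | ten-membered keto butenolide with cis C4=C5 and C8 silyl ether | CC(C)(C)[Si](C)(C)O[C@H]1C[C@@H](C)C(=O)CC/C(C)=C\[C@H]2OC(=O)C(COC(C)=O)=C12
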